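The earlier runs and the new flask come from a simulation on assumed constants; the scatter is artificial.

X falls faster than Q over Tuesday's tail, from 27.1% to 4.3% against 49.6% to 44.2%. That tail reads a loss of X of 1.00 /h. Tuesday's reading at 0.200 h, taken as a second-order pair of Q and Z, reads 22.3 /M/h. For the flask I replace the falling Q by its mean, the larger charge less half the smaller, 0.120 M. Z in the flask then goes pseudo-first-order at 2.68 /h, faster than X is lost.

| flask | Q | Z | remark | time | volume of the second phase over the first |
|---|---|---|---|---|---|
| Thursday's | 0.13 M | 0.16 M | run made earlier |  |  |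
| Tuesday's | 0.30 M | 0.16 M | run made earlier |  |  |
| Wednesday's | 0.20 M | 0.080 M | run made earlier |  |  |
| flask | 0.20 M | 0.160 M |  | 4.0 h | 1.0 |

| run | time / h | X / % | Q / % |
|---|---|---|---|
| Thursday's | 0.100 | 24.3 | 75.1 |
| Thursday's | 0.200 | 39.9 | 55.4 |
| Thursday's | 0.333 | 48.2 | 39.0 |
| Thursday's | 0.667 | 47.5 | 22.8 |
| Thursday's | 1.33 | 33.0 | 9.8 |
| Thursday's | 2.50 | 12.8 | 3.8 |
| Tuesday's | 0.100 | 21.3 | 78.5 |
| Tuesday's | 0.200 | 29.2 | 65.3 |
| Tuesday's | 0.333 | 34.4 | 58.1 |
| Tuesday's | 0.667 | 27.1 | 49.6 |
| Tuesday's | 1.33 | 14.2 | 47.7 |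
| Tuesday's | 2.50 | 4.3 | 44.2 |
| Wednesday's | 0.100 | 11.8 | 89.3 |
| Wednesday's | 0.250 | 20.8 | 74.4 |
| Wednesday's | 0.500 | 22.7 | 68.3 |
| Wednesday's | 1.00 | 16.3 | 62.3 |
| Wednesday's | 2.50 | 3.4 | 59.1 |

(scatter of a reading: 1 percentage point)

- in the second phase: Z; everything else is in the first
- charges count per volume of the first phase; a concentration in a rate is the amount of a species over the volume of its own phase; every rate counts per litre of the first phase
- the earlier runs hold the two phases in the same ratio of volumes as the flask asked about

1. the moment within 4.0 h at which there is most X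
2. the amount of X, in percent of the Q charged, at that time

My ladder has three rungs. Z's time is 0.373 h, X's time is 0.996 h, and the time allowed is 4.0 h. So I expect X in the flask to climb first, then drain, with its top between the first two rungs.

The flask holds less Z than Q, so Z is its limiting reagent and the ceiling is 80.0% of the Q charged. I carry the speed ratio, Z's rate over X's rate, 2.67. The top is the ceiling times the ratio raised to minus one over (ratio less one), which gives 44.4%.

Now I check the mean. Thursday's ratio is 2.11, with ceiling 100%, so the formula gives 51.1% against a reading of 48.2%. I scale by that, 0.944, and commit to 41.9%. The formula's time, 0.586 h, I hold loosely, since Thursday's readings at 0.333 h and 0.667 h differ by 0.7 percentage points, within their scatter.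

The forecast says 41.3% at 0.45 h: “The peak is broad”. Its time is earlier than mine.

The flask gives 41.6% at 0.416 h.

    J ⇌ Z, rate k1*([J] - [Z]/K1) per volume of the first phase (partition coefficient = 0.440, kL = 0.00240 /s)
    Q + J → X (k = 0.0140 /M/s)
    X → D (k = 3.10 × 10⁻⁴ /s)
    J ⇌ E (K = 0.620, k = 7.30 × 10⁻⁴ /s)
    2 Q → G (k = 8.60 × 10⁻⁶ /M/s)

My scaled height stands 0.30 points from the flask, and my time is late by 0.170 h. The neighbour charged with 0.80 M of Q takes the same reckoning. Its ceiling drops to 20.0%, and its ratio rises to 16.0. Scaled as before, the formula gives 15.7%. That neighbour gives a best of 15.3%. At its end, 68.9% of its Q is still there.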